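- Millimolar readings of L differ with the charge, so each is turned into a pure number, the log-conversion: the natural log of J charged over J left.

| flask | J | X | time |
|---|---|---|---|
| south-west | 100 mM | 300 mM |  |
| west | 60.0 mM | 260 mM |  |
| north-west | 150 mM | 300 mM |  |
| south | 33.0 mM | 900 mM | 22 h |

| run | time / h | [L] / mM |
|---|---|---|
| south-west run | 1.7 | 17.2 |
| south-west run | 5.1 | 30.6 |
| south-west run | 9.7 | 39.8 |
| south-west run | 15 | 45.6 |
| south-west run | 22 | 48.7 |
| west run | 1.7 | 10.7 |
| west run | 5.1 | 17.5 |
| west run | 9.7 | 22.5 |
| west run | 15 | 25.4 |
| west run | 22 | 28.0 |
| north-west run | 1.7 | 26.4 |
| north-west run | 5.1 | 49.4 |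
| north-west run | 9.7 | 60.7 |
| north-west run | 15 | 67.3 |
| north-west run | 22 | 72.0 |

(readings scatter by 0.5 mM)

* how the opening rate goes with [J] round the charge of the south-west run: the exponent of the rate at two percent of J gone to L (one fixed amount of L, the same in the runs compared)
* how the opening rate goes with [X] round the charge of the south-west run: the exponent of the rate at two percent of J gone to L
* the west run starts with 40.0 mM less of J and of X than the south-west run, and with no L. Compared where both hold the same amount of J, once fifteen percent of what the west run was charged with has turned into L, is the west run faster, slower or alike (within a tenth)?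
* L in the south run at 22 h, as a share of the J charged

- Overall: J + X -> L.
- Constant volume, constant temperature.
- "The second partner" is X.
- An order is taken over about fifteen percent of the charge, up and down.

- At the last reading the log-conversion is 0.667 in the south-west run and 0.654 in the north-west run, so this reckoning puts the exponent in J near one.
- The first readings of the west and south-west runs lie too close to fix the exponent in X, so one is assumed; the log-conversion per hour then follows the X standing.
- In the south-west run that pace falls from 0.0519 h⁻¹ early to 0.0130 h⁻¹ late, yet L accounts for just 48.7 mM of the 300 mM of X.
- Suppose, then, that X also fades in pairs. Its share standing would follow the dose, X charged times time, and late log-conversion would climb along the log of dose.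
- The dose slope, the log-conversion gained per natural-log unit of dose, reads 0.207 along time in the south-west run.
- The south run carries 3.00 times that X, which gives 59.1% at 22 h.
- The weak link is that slope, taken along time while the curve still bends. The late lag of the west run reads it along X instead: 0.272, a higher and noisier reading, giving 61.9%. This reckoning commits to 60.5%.
- At nearly equal J, 0.0493 M against 0.0513 M, the west run's mean rate up to its first reading, 6.29 mM h⁻¹, beats the south-west run's mean rate over its last interval, 0.443 mM h⁻¹, so this reckoning calls the west run faster.
- The forecast, reading the stall as one that “looks like an equilibrium”, gives 1, 0.1, faster and 74%, a share above this reckoning.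
- The flask gives 1.1, 1.0, faster and 61.9%.

    J + X → L (0.5616 L mol⁻¹ h⁻¹)
    2 X → Vo (1.202 L mol⁻¹ h⁻¹)
    J + X + L → 2 L (4.716 L² mol⁻² h⁻¹)

- The path from 2 X to Vo is the main reason for the south run's shortfall: the simulated south run without it reaches >99.9%. The south run's log-conversion of 0.964 means a dose slope of 0.270 above the south-west run. On the west run, the slope 0.207 lifts the south-west log-conversion to 0.693, and the X ratio stretches that time to 28.7 h. The simulated west run brings L to 0.5 of its charge at 28.9 h.

The numbers in the tables are calculated on assumed constants, noise included.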